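The piperidine ring A (N1, C2, C3, C4, C4a, C8a) is cut from carbocyclic ring B at C4–C4a and N1–C8a. The key step exploits the 1,3-relationship in ring B between nitrogen-bearing C8a and side-chain-bearing C5, with C4a between them: these map onto the two carbonyl carbons and the central CH2 of cyclohexane-1,3-dione. In one operation an L-alanine-derived γ-chloro amine salt (N1–C2–C3–C4, both stereocentres already set) condenses with one carbonyl and C-alkylates the resulting enaminone, giving a bicyclic vinylogous amide. The precursor is thus a symmetric achiral dione plus a four-atom amino halide; the leftover C5 carbonyl later carries the side chain.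

Key step: step 5

Remark: ring atoms follow decahydroquinoline numbering (N1, C2, C3, C4, C4a, C5 to C8, C8a; side chain C1' to C8'), and compounds 1, 6, 15 and 21 are assumed to be purchasable as such.

Step 1
Reactants: 1 tert-butyl {(2S)-1-[methoxy(methyl)amino]-1-oxopropan-2-yl}carbamate (Boc-L-alanine N-methoxy-N-methylamide)
Product: 2 tert-butyl [(2S)-4-chloro-3-oxobutan-2-yl]carbamate
Conditions: ICH2Cl, MeLi·LiBr, THF, −78 °C; then AcOH, −78 °C → rt
Reagents that add atoms: chloroiodomethane, ClCI
Why: Chloromethyllithium, generated in situ by iodine–lithium exchange, should add once to the Weinreb amide because the chelated tetrahedral adduct survives until the acidic quench, while prior N–H deprotonation of the carbamate shields the α-stereocentre from enolisation (Weinreb ketone synthesis with a lithium carbenoid).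

Step 2
Reactants: 2 tert-butyl [(2S)-4-chloro-3-oxobutan-2-yl]carbamate
Product: 3 tert-butyl [(2S,3S)-4-chloro-3-hydroxybutan-2-yl]carbamate
Conditions: LiAlH(OtBu)3, EtOH, −78 °C
Reagents that add atoms: none
Why: Hydride delivery to the lithium-chelated N-carbamoyl α-amino ketone (Cram-chelate model) from the side of the small α-hydrogen should set the carbinol centre (future C3) anti to nitrogen, as is typical of carbamate-protected α-amino chloromethyl ketones (chelation-controlled ketone reduction).

Step 3
Reactants: 3 tert-butyl [(2S,3S)-4-chloro-3-hydroxybutan-2-yl]carbamate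
Product: 4 tert-butyl [(2S,3S)-3-(benzyloxy)-4-chlorobutan-2-yl]carbamate
Conditions: benzyl 2,2,2-trichloroacetimidate, TfOH (cat.), CH2Cl2/cyclohexane, 0 °C → rt
Reagents that add atoms: benzyl 2,2,2-trichloroacetimidate, N=C(OCc1ccccc1)C(Cl)(Cl)Cl
Why: Acid-catalysed O-benzylation avoids any alkoxide, which would close the chlorohydrin to an epoxide, and touches neither stereocentre (imidate etherification).

Step 4
Reactants: 4 tert-butyl [(2S,3S)-3-(benzyloxy)-4-chlorobutan-2-yl]carbamate
Product: 5 (2S,3S)-3-(benzyloxy)-4-chlorobutan-2-aminium chloride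
Conditions: HCl (4 M in dioxane), 0 °C → rt
Reagents that add atoms: hydrogen chloride, Cl
Why: Acidolysis of the tert-butyl carbamate should give the amine as its hydrochloride, in which nitrogen is masked as ammonium and cannot alkylate the neighbouring chloride on storage (carbamate deprotection).

Step 5
Reactants: 5 (2S,3S)-3-(benzyloxy)-4-chlorobutan-2-aminium chloride; 6 cyclohexane-1,3-dione
Product: 9 (2S,3R)-3-(benzyloxy)-2-methyl-2,3,4,6,7,8-hexahydroquinolin-5(1H)-one, via chloro enaminone 7 (not isolated), via iodo enaminone 8 (not isolated)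
Conditions: Et3N, 4 Å MS, MeCN, 60 °C; then NaI, K2CO3, reflux
Reagents that add atoms: none
Why: The liberated primary amine adds to the enolised dione and loses water to give vinylogous amide 7 (N1–C8a), chloride–iodide exchange gives 8, and the enaminone α-carbon (the central dione carbon, now C4a) displaces iodide intramolecularly, the resulting iminium losing a proton to K2CO3 to restore the conjugated enaminone 9 (C4–C4a). The closest known reaction type is the alkylative aza-annulation of cyclic 1,3-diones with ω-haloalkylamines to hexahydroquinolin-5-ones. The one ring closed is ring A, by a 6-exo-tet displacement in which the nucleophilic C=C lies inside the new ring (6-(enolendo)-exo-tet). No stereocentre is created and none is at risk, since C2 and C3 carry no acidifying group and the SN2 carbon C4 is not stereogenic. The step needs C-alkylation over N- or O-alkylation and condensation ahead of any intermolecular N-alkylation: the tether makes N-attack a four-membered and O-attack an eight-membered closure, the chloride stays inert until iodide is added after the enaminone has formed, and the mirror-symmetric dione removes any choice between the two carbonyls.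

Step 6
Reactants: 9 (2S,3R)-3-(benzyloxy)-2-methyl-2,3,4,6,7,8-hexahydroquinolin-5(1H)-one
Product: 11 tert-butyl (2S,3R,8aR)-3-(benzyloxy)-5-hydroxy-2-methyloctahydroquinoline-1(2H)-carboxylate (mixed C4a/C5 epimers), via amino alcohol 10 (not isolated)
Conditions: NaBH4, AcOH, 10 °C → rt; aq NaOH work-up; then Boc2O, THF, 50 °C
Reagents that add atoms: di-tert-butyl dicarbonate, CC(C)(C)OC(=O)OC(=O)OC(C)(C)C
Why: In acetic acid the enaminone is C-protonated at C4a to the cyclic iminium N1=C8a, and stereoelectronically controlled axial hydride addition to the half-chair with the C2 methyl pseudo-equatorial should place H8a cis to H2 (2,8a-cis piperidine), the C5 ketone being reduced as well and the unselective C4a and C5 centres being corrected in step 7 (acyloxyborohydride reduction of a β-enaminone, then N-carbamoylation).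

Step 7
Reactants: 11 tert-butyl (2S,3R,8aR)-3-(benzyloxy)-5-hydroxy-2-methyloctahydroquinoline-1(2H)-carboxylate (mixed C4a/C5 epimers)
Product: 13 tert-butyl (2S,3R,4aR,8aR)-3-(benzyloxy)-2-methyl-5-oxooctahydroquinoline-1(2H)-carboxylate (cis-fused), via ketone epimer mixture 12 (not isolated)
Conditions: Dess–Martin periodinane, CH2Cl2, rt; then K2CO3, MeOH, rt
Reagents that add atoms: none
Why: Oxidation erases C5, and base-mediated enolisation then lets C4a settle in the cis-fused ketone, which should be favoured because the carbamate forces the C2 methyl and the C8a–C8 bond axial to escape A(1,3) strain, an arrangement that only cis fusion (C4a–C5 equatorial on ring A) accommodates (Dess–Martin oxidation followed by thermodynamic epimerisation α to a ketone).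

Step 8
Reactants: 13 tert-butyl (2S,3R,4aR,8aR)-3-(benzyloxy)-2-methyl-5-oxooctahydroquinoline-1(2H)-carboxylate
Product: 14 tert-butyl (2S,3R,4aR,8aR)-3-(benzyloxy)-2-methyl-5-{[(trifluoromethyl)sulfonyl]oxy}-3,4,4a,7,8,8a-hexahydroquinoline-1(2H)-carboxylate
Conditions: KN(SiMe3)2, THF, −78 °C; then PhNTf2, −78 → 0 °C
Reagents that add atoms: N-phenylbis(trifluoromethanesulfonimide), O=S(=O)(N(c1ccccc1)S(=O)(=O)C(F)(F)F)C(F)(F)F
Why: Kinetic deprotonation should remove an axial C6 hydrogen rather than the hindered C4a methine, whose hydrogen is equatorial on ring B and poorly aligned with the carbonyl, so the Δ5,6 enol triflate forms without touching the ring-fusion centres (regioselective enolate O-triflation).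

Step 9
Reactants: 15 (2R)-2-propyloxirane
Product: 16 (4R)-oct-7-en-4-ol
Conditions: allylmagnesium bromide, CuI (cat.), THF, −30 → 0 °C; then sat. aq NH4Cl
Reagents that add atoms: allylmagnesium bromide, C=CC[Mg]Br
Why: Copper-catalysed SN2 opening of the terminal epoxide occurs at the unsubstituted carbon, so the C–O bond at the stereocentre is untouched and the (R) configuration (future C5') is carried over (organocuprate epoxide opening).

Step 10
Reactants: 16 (4R)-oct-7-en-4-ol
Product: 17 tert-butyl(dimethyl){[(4R)-oct-7-en-4-yl]oxy}silane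
Conditions: TBSCl, imidazole, DMF, rt
Reagents that add atoms: tert-butyl(chloro)dimethylsilane, CC(C)(C)[Si](C)(C)Cl
Why: Silylation of the secondary alcohol gives an ether that should survive the borane, the basic palladium coupling and hydrogenation but fall to acid at the end (silyl ether protection).

Step 11
Reactants: 17 tert-butyl(dimethyl){[(4R)-oct-7-en-4-yl]oxy}silane; 14 tert-butyl (2S,3R,4aR,8aR)-3-(benzyloxy)-2-methyl-5-{[(trifluoromethyl)sulfonyl]oxy}-3,4,4a,7,8,8a-hexahydroquinoline-1(2H)-carboxylate
Product: 19 tert-butyl (2S,3R,4aS,8aR)-3-(benzyloxy)-5-[(5R)-5-{[tert-butyl(dimethyl)silyl]oxy}octyl]-2-methyl-3,4,4a,7,8,8a-hexahydroquinoline-1(2H)-carboxylate, via B-alkyl borane 18 (not isolated)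
Conditions: 17, 9-BBN, THF, 0 °C → rt; then 14, Pd(dppf)Cl2 (dppf = 1,1'-bis(diphenylphosphino)ferrocene), AsPh3, Cs2CO3, DMF/H2O, rt → 50 °C
Reagents that add atoms: none
Why: Anti-Markovnikov hydroboration gives a primary B-alkyl borane that, after oxidative addition of the cyclohexenyl triflate to zerovalent palladium, transmetalates under basic conditions and reductively eliminates to create the C5–C1' bond without affecting any stereocentre (B-alkyl Suzuki–Miyaura coupling).

Step 12
Reactants: 19 tert-butyl (2S,3R,4aS,8aR)-3-(benzyloxy)-5-[(5R)-5-{[tert-butyl(dimethyl)silyl]oxy}octyl]-2-methyl-3,4,4a,7,8,8a-hexahydroquinoline-1(2H)-carboxylate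
Product: 20 tert-butyl (2S,3R,4aS,5S,8aR)-5-[(5R)-5-{[tert-butyl(dimethyl)silyl]oxy}octyl]-3-hydroxy-2-methyloctahydroquinoline-1(2H)-carboxylate
Conditions: H2 (5 atm), Pd(OH)2/C, EtOAc, rt
Reagents that add atoms: none
Why: Heterogeneous syn-addition of hydrogen to C5=C6 should occur from the convex face that carries H4a and H8a, the other face being shielded by the pseudoaxial C4 methylene that the carbamate-locked conformer and A(1,2) strain with the C5 chain hold in place, which sets C5 (5S, H5 cis to H4a), while the benzyl ether is hydrogenolysed in the same operation (catalytic hydrogenation and hydrogenolysis).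

Step 13
Reactants: 21 (2E)-hex-2-enal
Product: 22 (2E,4E)-octa-2,4-dienoic acid
Conditions: malonic acid, pyridine, piperidine (cat.), 90 °C
Reagents that add atoms: malonic acid, OC(=O)CC(=O)O
Why: Decarboxylative Knoevenagel condensation (Doebner modification) should form the new C2=C3 bond with E geometry under thermodynamic control while the existing E alkene is untouched.

Step 14
Reactants: 20 tert-butyl (2S,3R,4aS,5S,8aR)-5-[(5R)-5-{[tert-butyl(dimethyl)silyl]oxy}octyl]-3-hydroxy-2-methyloctahydroquinoline-1(2H)-carboxylate; 22 (2E,4E)-octa-2,4-dienoic acid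
Product: 23 tert-butyl (2S,3R,4aS,5S,8aR)-5-[(5R)-5-{[tert-butyl(dimethyl)silyl]oxy}octyl]-2-methyl-3-{[(2E,4E)-octa-2,4-dienoyl]oxy}octahydroquinoline-1(2H)-carboxylate
Conditions: EDC·HCl, DMAP, CH2Cl2, 0 °C → rt
Reagents that add atoms: none
Why: Carbodiimide activation with acyl transfer through the acylpyridinium (Steglich esterification) should acylate the only free hydroxyl, at C3, with retention because the C3–O bond is not broken.

Step 15
Reactants: 23 tert-butyl (2S,3R,4aS,5S,8aR)-5-[(5R)-5-{[tert-butyl(dimethyl)silyl]oxy}octyl]-2-methyl-3-{[(2E,4E)-octa-2,4-dienoyl]oxy}octahydroquinoline-1(2H)-carboxylate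
Product: 24 lepadin H, (2S,3R,4aS,5S,8aR)-5-[(5R)-5-hydroxyoctyl]-2-methyldecahydroquinolin-3-yl (2E,4E)-octa-2,4-dienoate
Conditions: TFA/H2O (9:1), CH2Cl2, 0 °C → rt; then aq NaHCO3
Reagents that add atoms: none
Why: Trifluoroacetic acid should cleave the tert-butyl carbamate by tert-butyl cation loss and decarboxylation and, with water, protodesilylate the secondary silyl ether, whereas the dienoate ester is inert to non-nucleophilic acid (global acidolytic deprotection).

Compound list
1 | tert-butyl {(2S)-1-[methoxy(methyl)amino]-1-oxopropan-2-yl}carbamate | C[C@H](NC(=O)OC(C)(C)C)C(=O)N(C)OC | starting material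
2 | tert-butyl [(2S)-4-chloro-3-oxobutan-2-yl]carbamate | C[C@H](NC(=O)OC(C)(C)C)C(=O)CCl | intermediate
3 | tert-butyl [(2S,3S)-4-chloro-3-hydroxybutan-2-yl]carbamate | C[C@H](NC(=O)OC(C)(C)C)[C@H](O)CCl | intermediate
4 | tert-butyl [(2S,3S)-3-(benzyloxy)-4-chlorobutan-2-yl]carbamate | C[C@H](NC(=O)OC(C)(C)C)[C@H](OCc1ccccc1)CCl | intermediate
5 | (2S,3S)-3-(benzyloxy)-4-chlorobutan-2-aminium chloride | C[C@H]([NH3+])[C@H](OCc1ccccc1)CCl.[Cl-] | intermediate
6 | cyclohexane-1,3-dione | O=C1CCCC(=O)C1 | starting material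
7 | 3-{[(2S,3S)-3-(benzyloxy)-4-chlorobutan-2-yl]amino}cyclohex-2-en-1-one (not isolated) | C[C@H](NC1=CC(=O)CCC1)[C@H](OCc1ccccc1)CCl | intermediate
8 | 3-{[(2S,3S)-3-(benzyloxy)-4-iodobutan-2-yl]amino}cyclohex-2-en-1-one (not isolated) | C[C@H](NC1=CC(=O)CCC1)[C@H](OCc1ccccc1)CI | intermediate
9 | (2S,3R)-3-(benzyloxy)-2-methyl-2,3,4,6,7,8-hexahydroquinolin-5(1H)-one | C[C@@H]1NC2=C(C[C@H]1OCc1ccccc1)C(=O)CCC2 | intermediate
10 | (2S,3R,8aR)-3-(benzyloxy)-2-methyldecahydroquinolin-5-ol, mixed C4a/C5 epimers (not isolated) | C[C@@H]1N[C@@H]2CCCC(O)C2C[C@H]1OCc1ccccc1 | intermediate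
11 | tert-butyl (2S,3R,8aR)-3-(benzyloxy)-5-hydroxy-2-methyloctahydroquinoline-1(2H)-carboxylate, mixed C4a/C5 epimers | C[C@@H]1N(C(=O)OC(C)(C)C)[C@@H]2CCCC(O)C2C[C@H]1OCc1ccccc1 | intermediate
12 | tert-butyl (2S,3R,8aR)-3-(benzyloxy)-2-methyl-5-oxooctahydroquinoline-1(2H)-carboxylate, mixed C4a epimers (not isolated) | C[C@@H]1N(C(=O)OC(C)(C)C)[C@@H]2CCCC(=O)C2C[C@H]1OCc1ccccc1 | intermediate
13 | tert-butyl (2S,3R,4aR,8aR)-3-(benzyloxy)-2-methyl-5-oxooctahydroquinoline-1(2H)-carboxylate (cis-fused) | C[C@@H]1N(C(=O)OC(C)(C)C)[C@@H]2CCCC(=O)[C@@H]2C[C@H]1OCc1ccccc1 | intermediate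
14 | tert-butyl (2S,3R,4aR,8aR)-3-(benzyloxy)-2-methyl-5-{[(trifluoromethyl)sulfonyl]oxy}-3,4,4a,7,8,8a-hexahydroquinoline-1(2H)-carboxylate | C[C@@H]1N(C(=O)OC(C)(C)C)[C@@H]2CCC=C(OS(=O)(=O)C(F)(F)F)[C@@H]2C[C@H]1OCc1ccccc1 | intermediate
15 | (2R)-2-propyloxirane | CCC[C@@H]1CO1 | starting material
16 | (4R)-oct-7-en-4-ol | CCC[C@@H](O)CCC=C | intermediate
17 | tert-butyl(dimethyl){[(4R)-oct-7-en-4-yl]oxy}silane | CCC[C@@H](O[Si](C)(C)C(C)(C)C)CCC=C | intermediate
18 | 9-[(5R)-5-{[tert-butyl(dimethyl)silyl]oxy}octyl]-9-borabicyclo[3.3.1]nonane (not isolated) | CCC[C@@H](O[Si](C)(C)C(C)(C)C)CCCCB1C2CCCC1CCC2 | intermediate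
19 | tert-butyl (2S,3R,4aS,8aR)-3-(benzyloxy)-5-[(5R)-5-{[tert-butyl(dimethyl)silyl]oxy}octyl]-2-methyl-3,4,4a,7,8,8a-hexahydroquinoline-1(2H)-carboxylate | C[C@@H]1N(C(=O)OC(C)(C)C)[C@@H]2CCC=C(CCCC[C@H](O[Si](C)(C)C(C)(C)C)CCC)[C@@H]2C[C@H]1OCc1ccccc1 | intermediate
20 | tert-butyl (2S,3R,4aS,5S,8aR)-5-[(5R)-5-{[tert-butyl(dimethyl)silyl]oxy}octyl]-3-hydroxy-2-methyloctahydroquinoline-1(2H)-carboxylate | C[C@@H]1N(C(=O)OC(C)(C)C)[C@@H]2CCC[C@H](CCCC[C@H](O[Si](C)(C)C(C)(C)C)CCC)[C@@H]2C[C@H]1O | intermediate
21 | (2E)-hex-2-enal | CCC/C=C/C=O | starting material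
22 | (2E,4E)-octa-2,4-dienoic acid | CCC/C=C/C=C/C(=O)O | intermediate
23 | tert-butyl (2S,3R,4aS,5S,8aR)-5-[(5R)-5-{[tert-butyl(dimethyl)silyl]oxy}octyl]-2-methyl-3-{[(2E,4E)-octa-2,4-dienoyl]oxy}octahydroquinoline-1(2H)-carboxylate | C[C@@H]1N(C(=O)OC(C)(C)C)[C@@H]2CCC[C@H](CCCC[C@H](O[Si](C)(C)C(C)(C)C)CCC)[C@@H]2C[C@H]1OC(=O)/C=C/C=C/CCC | intermediate
24 | lepadin H, (2S,3R,4aS,5S,8aR)-5-[(5R)-5-hydroxyoctyl]-2-methyldecahydroquinolin-3-yl (2E,4E)-octa-2,4-dienoate | CCC/C=C/C=C/C(=O)O[C@@H]1C[C@H]2[C@@H](CCCC[C@H](O)CCC)CCC[C@H]2N[C@H]1C | target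

Total step count: 15. Longest linear sequence: 12 steps (steps 1 to 8, 11, 12, 14, 15).

Steps most likely to fail

Step 5. The ring-closing SN2 at C4 is slowed by the adjacent benzyloxy-bearing carbon, so the sequence may stall at the monocyclic enaminone or give way to intermolecular N-alkylation and loss of hydrogen halide. The fallback forms the C4–C4a bond first by a reductive Knoevenagel alkylation, which involves no displacement by a weak carbon nucleophile; it sets out from 4 and returns at 9. Chloride 4 is heated with CsOAc (NaI cat., DMF, 90 °C) to give tert-butyl [(2S,3S)-4-acetoxy-3-(benzyloxy)butan-2-yl]carbamate F1. K2CO3 in MeOH cleaves this to tert-butyl [(2S,3S)-3-(benzyloxy)-4-hydroxybutan-2-yl]carbamate F2. Dess–Martin oxidation gives tert-butyl [(2S,3S)-3-(benzyloxy)-4-oxobutan-2-yl]carbamate F3. F3 undergoes three-component reductive alkylation of dione 6 (L-proline cat., Hantzsch ester, CH2Cl2, rt; Knoevenagel condensation, then conjugate hydride transfer) to give tert-butyl [(2S,3R)-3-(benzyloxy)-4-(2,6-dioxocyclohexyl)butan-2-yl]carbamate F4. TFA in CH2Cl2 then removes the carbamate and the freed amine should condense spontaneously with a ring carbonyl to give 9.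

Step 6. Hydride may be delivered to the wrong face of the iminium (giving the 2,8a-trans series, which cannot be corrected later), or reduction of the weakly basic vinylogous amide may be incomplete. The fallback replaces kinetic hydride control by thermodynamic control at C8a; it sets out from 9 and returns at 12. Enaminone 9 is hydrogenated only to the β-amino ketone stage (H2, Pt/C, AcOH). The crude secondary amine is then warmed with K2CO3 in MeOH, so that reversible retro-aza-Michael opening and re-closure together with enolisation at C4a should funnel the material to the 2,8a-cis-diequatorial amino ketone (2S,3R,8aR)-3-(benzyloxy)-2-methyloctahydroquinolin-5(1H)-one F5 (mixed C4a epimers). Boc2O then gives ketone mixture 12, which is equilibrated to 13 as in the second stage of step 7.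

Step 12. On palladium the C5=C6 bond may migrate toward C4a before it is saturated, or hydrogen may be delivered in part to the concave face; either process would erode the C4a/C5 configuration. The fallback separates saturation from debenzylation and uses a stepwise radical hydrogen-atom-transfer reduction, in which no metal hydride addition–elimination can move the alkene and the tertiary C5 radical is quenched from the open face; it sets out from 19 and returns at 20. Alkene 19 is treated with Mn(dpm)3 (tris(dipivaloylmethanato)manganese, cat.), PhSiH3 and tert-butyl hydroperoxide in iPrOH at rt (Mukaiyama-type hydrogenation) to give tert-butyl (2S,3R,4aS,5S,8aR)-3-(benzyloxy)-5-[(5R)-5-{[tert-butyl(dimethyl)silyl]oxy}octyl]-2-methyloctahydroquinoline-1(2H)-carboxylate F6. Hydrogenolysis of the benzyl ether (H2, Pd/C, EtOAc) then gives 20.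

Further compounds
F1 | step 5 | tert-butyl [(2S,3S)-4-acetoxy-3-(benzyloxy)butan-2-yl]carbamate | C[C@H](NC(=O)OC(C)(C)C)[C@H](OCc1ccccc1)COC(C)=O
F2 | step 5 | tert-butyl [(2S,3S)-3-(benzyloxy)-4-hydroxybutan-2-yl]carbamate | C[C@H](NC(=O)OC(C)(C)C)[C@H](OCc1ccccc1)CO
F3 | step 5 | tert-butyl [(2S,3S)-3-(benzyloxy)-4-oxobutan-2-yl]carbamate | C[C@H](NC(=O)OC(C)(C)C)[C@H](OCc1ccccc1)C=O
F4 | step 5 | tert-butyl [(2S,3R)-3-(benzyloxy)-4-(2,6-dioxocyclohexyl)butan-2-yl]carbamate | C[C@H](NC(=O)OC(C)(C)C)[C@H](OCc1ccccc1)CC1C(=O)CCCC1=O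
F5 | step 6 | (2S,3R,8aR)-3-(benzyloxy)-2-methyloctahydroquinolin-5(1H)-one, mixed C4a epimers | C[C@@H]1N[C@@H]2CCCC(=O)C2C[C@H]1OCc1ccccc1
F6 | step 12 | tert-butyl (2S,3R,4aS,5S,8aR)-3-(benzyloxy)-5-[(5R)-5-{[tert-butyl(dimethyl)silyl]oxy}octyl]-2-methyloctahydroquinoline-1(2H)-carboxylate | C[C@@H]1N(C(=O)OC(C)(C)C)[C@@H]2CCC[C@H](CCCC[C@H](O[Si](C)(C)C(C)(C)C)CCC)[C@@H]2C[C@H]1OCc1ccccc1
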